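**Plan**

1. Locants used throughout: ring A = C1 (CH bearing isopropenyl), C2H=C3(CH3), C4 (CH bearing C7H2–OAr), C5 (quaternary; CH3 and C8H2–C9H2–C10O2H), C6H2.
2. Enabling feature: C7 (on C4) and C8 (on C5) are cis on neighbouring ring-A carbons, so they can be read as the carbonyl carbon and the acetal carbon of a cis-fused γ-lactone (ring B: C4–C7–O–C8–C5), that is, a 4-methyl-5-alkoxybutenolide whose C4=C5 alkene is a dienophile. The face of ring A that carries C7 and C8 is called the lactone face, the other the methyl face.
3. Cuts, in retrosynthetic order: the C7–O(aryl) ether; C8=C9 (two-carbon olefination); the C1–isopropenyl bond; finally C3–C4 and C5–C6 together, which opens ring A to a 2-silyloxypenta-1,3-diene and the butenolide.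
4. Forward: ring A is closed onto the preformed ring B in one cycloaddition; the silyl enol ether becomes the C2=C3 enone; C1 is reduced and substituted by isopropenyl; ring B is opened, C8 is extended to the propanoate chain, C7 is reduced and joined to umbelliferone.
5. Stereochemistry: the menthyl acetal at C8 sends the diene to the opposite face and so fixes C4 and C5 absolutely (their cis relation follows from suprafacial addition); C1 comes from a catalyst-controlled ketone reduction followed by an allylic coupling that proceeds with inversion.

Key step: step 3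

Assumption: the two acetal epimers formed in step 1 are taken to be separable by crystallisation and interconvertible under acid, so that material is funnelled into the (5R) acetal; if the crystalline epimer from (−)-menthol were (5S), (+)-menthol would give the crystalline acetal with the required (R) acetal carbon.

**Route**

Step 1
Reactants: 1 5-hydroxy-4-methylfuran-2(5H)-one; 2 (−)-menthol
Product: 3 (5R)-5-(l-menthyloxy)-4-methylfuran-2(5H)-one
Conditions: p-TsOH·H2O (cat.), toluene, reflux, Dean–Stark; crystallisation from hexane; mother liquor re-equilibrated with acid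
Reagents that add atoms: none
Why: Acid-catalysed acetalisation of the cyclic hemiacetal (pseudo-acid) with removal of water gives the pseudo-ester, and because the acetal carbon epimerises through the oxocarbenium ion under the same conditions the (5R) epimer can be collected by crystallisation while the rest is recycled.

Step 2
Reactants: 4 (E)-pent-3-en-2-one
Product: 5 (E)-2-(tert-butyldimethylsilyloxy)penta-1,3-diene
Conditions: TBSOTf (1.1 equiv), Et3N (1.5 equiv), Et2O, 0 °C
Reagents that add atoms: tert-butyldimethylsilyl trifluoromethanesulfonate, CC(C)(C)[Si](C)(C)OS(=O)(=O)C(F)(F)F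
Why: Soft enolisation (silyl dienol ether formation), in which O-silylation activates the ketone and the amine removes a proton from the α′-methyl group, should give the cross-conjugated 2-silyloxydiene with the E geometry of the propenyl unit retained.

Step 3
Reactants: 3 (5R)-5-(l-menthyloxy)-4-methylfuran-2(5H)-one; 5 (E)-2-(tert-butyldimethylsilyloxy)penta-1,3-diene
Product: 6 cis-fused Diels–Alder adduct (silyl enol ether at C1=C2, lactone menthyl acetal)
Conditions: 5 (3 equiv), 2,6-di-tert-butyl-4-methylphenol (cat.), CH2Cl2, 13 kbar, 40 °C
Reagents that add atoms: none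
Why: A concerted, suprafacial [4+2] cycloaddition of normal electron demand (Diels–Alder reaction; closest known class: 5-alkoxy- and 5-menthyloxybutenolides with 2-silyloxydienes) joins C6 to C5 and C3 to C4 in one event. It closes ring A as a six-membered carbocycle by intermolecular cycloaddition across the C4=C5 bond of the existing lactone ring B, and because both bonds form on one face of that alkene the ring fusion is cis, which is the cis relation of C7 and C8 in the target. Regiochemistry: the silyloxy group at C1 makes the C6 methylene the nucleophilic diene terminus, which pairs with the electrophilic β-carbon C5, while the methyl-bearing terminus C3 pairs with the α-carbon C4, an orientation that is also the sterically easier one. The absolute configuration of C4 and C5 is controlled by the acetal stereocentre C8, since the diene should add to the butenolide face opposite the menthyloxy group, and with the (R) acetal this face leads to the configuration of the target. The C3 stereocentre is set by the E geometry of the diene together with the endo transition state, but it is removed in step 4, so endo/exo selectivity is not required. The selectivities needed are therefore facial and regiochemical, and high pressure is chosen to overcome the retarding β-methyl group without heat or a Lewis acid that would endanger the acetal and the silyl enol ether.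

Step 4
Reactants: 6 cis-fused Diels–Alder adduct
Product: 7 enone lactone acetal (C1 ketone, C2=C3 alkene)
Conditions: Pd(OAc)2 (1.1 equiv), MeCN, 25 °C
Reagents that add atoms: none
Why: Saegusa–Ito oxidation, in which divalent palladium converts the silyl enol ether into a C2-bound palladium enolate and syn β-hydride elimination of C3–H (the only β-hydrogen relative to palladium) gives the C2=C3 enone and removes the superfluous C3 stereocentre.

Step 5
Reactants: 7 enone lactone acetal
Product: 8 (1R)-allylic alcohol (C1 hydroxyl on the methyl face)
Conditions: (S)-2-methyl-CBS-oxazaborolidine [(S)-1-methyl-3,3-diphenyltetrahydro-1H,3H-pyrrolo[1,2-c][1,3,2]oxazaborole] (0.2 equiv), catecholborane (1.5 equiv), toluene, −78 °C; MeOH, then pH 7 buffer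
Reagents that add atoms: none
Why: Corey–Bakshi–Shibata reduction, a 1,2-selective carbonyl reduction in which the alkenyl arm (C2) acts as the large group, so the (S) catalyst should deliver hydride to the lactone face of C1 and give the (1R) carbinol, the same sense expected from the ring itself because the axial C5 methyl group screens the methyl face, while lactone and acetal are inert to catecholborane at this temperature.

Step 6
Reactants: 8 (1R)-allylic alcohol
Product: 9 allylic acetate
Conditions: Ac2O, pyridine, 4-(dimethylamino)pyridine (cat.), CH2Cl2, 0 → 23 °C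
Reagents that add atoms: acetic anhydride, CC(=O)OC(C)=O
Why: Nucleophile-catalysed O-acylation of the secondary allylic alcohol proceeds with retention at C1 and installs a leaving group whose anion (acetate) is too weakly basic to open the lactone acetal or enolise C4 in the next step.

Step 7
Reactants: 9 allylic acetate
Product: 10 C1-isopropenyl lactone acetal
Conditions: tributyl(isopropenyl)stannane (1.5 equiv), Pd2(dba)3·CHCl3 (5 mol %), LiCl (3 equiv), DMF, 40 °C
Reagents that add atoms: tributyl(prop-1-en-2-yl)stannane, C=C(C)[Sn](CCCC)(CCCC)CCCC
Why: Stille-type allylic cross-coupling, in which zerovalent palladium ionises the acetate with inversion to a π-allyl complex (C1–C2–C3) on the lactone face and transmetalation from tin followed by reductive elimination with retention places the isopropenyl group on that same face at the less substituted terminus C1, so C1 is set by overall inversion (isopropenyl cis to C7 and C8) and the alkene stays at C2=C3.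

Step 8
Reactants: 10 C1-isopropenyl lactone acetal
Product: 12 hydroxy lactone pseudo-acid (C8 anomers), via open-chain aldehyde lithium carboxylate 11 (not isolated)
Conditions: LiOH·H2O (3 equiv), THF/H2O, 0 → 23 °C; then 1 M HCl to pH 3, 0 °C
Reagents that add atoms: lithium hydroxide, [Li+].[OH-]
Why: Saponification of a pseudo-ester, in which hydroxide opens the γ-lactone at C7, the released C8 hemiacetal alkoxide collapses to the aldehyde with loss of mentholate and acidification lets the cis-disposed acid and aldehyde close to the hydroxy lactone, with C5 quaternary and C4 shielded as a carboxylate α-carbon so that no ring stereocentre should epimerise.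

Step 9
Reactants: 12 hydroxy lactone pseudo-acid
Product: 13 (E)-enoate acid (C7O2H on C4, (E)-CH=CH–CO2Me on C5)
Conditions: Ph3P=CHCO2Me (2.5 equiv), toluene, 80 °C
Reagents that add atoms: methyl (triphenylphosphoranylidene)acetate, COC(=O)C=P(c1ccccc1)(c1ccccc1)c1ccccc1
Why: Wittig olefination of a lactol-type pseudo-acid, in which the equilibrium share of the open C8 aldehyde is trapped by the stabilised ylide to give the E-configured C8=C9 enoate while C7 is released as the free acid, the aldehyde having no α-hydrogen and therefore no way to epimerise.

Step 10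
Reactants: 13 (E)-enoate acid
Product: 14 saturated methyl ester acid
Conditions: Mg turnings (10 equiv), MeOH, 0 → 23 °C; then 1 M HCl, 0 °C
Reagents that add atoms: none
Why: Dissolving-metal conjugate reduction (magnesium in methanol), in which electron transfer occurs only to the conjugated ester, so C8=C9 should be saturated while the isolated C2=C3 and isopropenyl alkenes and the carboxylate are left alone and the methyl ester is unchanged by the methoxide formed.

Step 11
Reactants: 14 saturated methyl ester acid
Product: 16 primary alcohol methyl ester, via mixed isobutyl carbonic anhydride 15 (not isolated)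
Conditions: i-BuOCOCl, N-methylmorpholine, THF, −15 °C; then NaBH4, H2O, 0 °C
Reagents that add atoms: none
Why: Mixed-anhydride activation followed by borohydride reduction converts the C7 acid into the C7 primary alcohol chemoselectively, since NaBH4 leaves the methyl ester and both alkenes untouched (a borane reagent is avoided because it would hydroborate the isopropenyl group) and the cold, brief exposure to N-methylmorpholine should not epimerise C4.

Step 12
Reactants: 16 primary alcohol methyl ester; 17 umbelliferone
Product: 18 coumarinyl ether methyl ester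
Conditions: PPh3, DIAD, THF, 0 → 23 °C
Reagents that add atoms: none
Why: Mitsunobu etherification, in which the acidic 7-hydroxycoumarin is alkylated on oxygen by the alkoxyphosphonium ion of the β-branched primary alcohol at C7 (not a stereocentre) under neutral conditions that leave ester, alkenes and coumarin intact.

Step 13
Reactants: 18 coumarinyl ether methyl ester
Product: 20 target acid CNP0301632.1, via ring-opened coumarinate trilithium salt 19 (not isolated)
Conditions: LiOH·H2O (4 equiv), THF/H2O, 23 °C; then 1 M HCl to pH 2, 0 °C
Reagents that add atoms: lithium hydroxide, [Li+].[OH-]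
Why: Ester saponification, in which hydroxide cleaves the methyl ester and should also open the coumarin lactone to the (Z)-2-hydroxycinnamate, which keeps its Z geometry and relactonises on acidification, while no stereocentre bears an acidic hydrogen at this stage.

**Compound list**

1 | 5-hydroxy-4-methylfuran-2(5H)-one (racemic pseudo-acid) | CC1=CC(=O)OC1O | starting material
2 | (−)-menthol, (1R,2S,5R)-5-methyl-2-(propan-2-yl)cyclohexan-1-ol | CC(C)[C@@H]1CC[C@@H](C)C[C@H]1O | starting material
3 | (5R)-4-methyl-5-{[(1R,2S,5R)-5-methyl-2-(propan-2-yl)cyclohexyl]oxy}furan-2(5H)-one | CC1=CC(=O)O[C@H]1O[C@@H]2C[C@H](C)CC[C@H]2C(C)C | intermediate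
4 | (E)-pent-3-en-2-one | C/C=C/C(C)=O | starting material
5 | (E)-2-[(tert-butyldimethylsilyl)oxy]penta-1,3-diene | C=C(O[Si](C)(C)C(C)(C)C)/C=C/C | intermediate
6 | (3R,3aR,7S,7aS)-5-[(tert-butyldimethylsilyl)oxy]-3-(l-menthyloxy)-3a,7-dimethyl-3a,4,7,7a-tetrahydro-2-benzofuran-1(3H)-one (cis-fused; C3 methyl cis to the lactone) | CC(C)(C)[Si](C)(C)OC1=C[C@H](C)[C@H](C2=O)[C@](C)([C@H](O[C@@H]3C[C@H](C)CC[C@H]3C(C)C)O2)C1 | intermediate
7 | (3R,3aR,7aS)-3-(l-menthyloxy)-3a,7-dimethyl-3a,7a-dihydro-2-benzofuran-1,5(3H,4H)-dione (enone lactone acetal) | O=C1C=C(C)[C@H](C2=O)[C@](C)([C@H](O[C@@H]3C[C@H](C)CC[C@H]3C(C)C)O2)C1 | intermediate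
8 | (3R,3aR,5R,7aS)-5-hydroxy-3-(l-menthyloxy)-3a,7-dimethyl-3a,4,5,7a-tetrahydro-2-benzofuran-1(3H)-one (hydroxyl trans to the lactone ring) | O[C@H]1C=C(C)[C@H](C2=O)[C@](C)([C@H](O[C@@H]3C[C@H](C)CC[C@H]3C(C)C)O2)C1 | intermediate
9 | acetate of 8, (3R,3aR,5R,7aS)-configured | CC(=O)O[C@H]1C=C(C)[C@H](C2=O)[C@](C)([C@H](O[C@@H]3C[C@H](C)CC[C@H]3C(C)C)O2)C1 | intermediate
10 | (3R,3aR,5S,7aS)-3-(l-menthyloxy)-3a,7-dimethyl-5-(prop-1-en-2-yl)-3a,4,5,7a-tetrahydro-2-benzofuran-1(3H)-one (isopropenyl cis to the lactone ring) | C=C(C)[C@@H]1C=C(C)[C@H](C2=O)[C@](C)([C@H](O[C@@H]3C[C@H](C)CC[C@H]3C(C)C)O2)C1 | intermediate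
11 | lithium carboxylate of the ring-opened C8 aldehyde (C7 carboxylate on C4, formyl on C5, ring configuration as in 10) | C=C(C)[C@@H]1C=C(C)[C@H](C(=O)[O-])[C@](C)(C=O)C1.[Li+] | intermediate
12 | (3aR,5S,7aS)-3-hydroxy-3a,7-dimethyl-5-(prop-1-en-2-yl)-3a,4,5,7a-tetrahydro-2-benzofuran-1(3H)-one (both C3 anomers) | C=C(C)[C@@H]1C=C(C)[C@H](C2=O)[C@](C)(C(O)O2)C1 | intermediate
13 | 6-[(E)-3-methoxy-3-oxoprop-1-en-1-yl]-2,6-dimethyl-4-(prop-1-en-2-yl)cyclohex-2-ene-1-carboxylic acid, the three side arms on C1, C4 and C5 (locants of the plan) all cis | C=C(C)[C@@H]1C=C(C)[C@H](C(=O)O)[C@](C)(/C=C/C(=O)OC)C1 | intermediate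
14 | (1R,4S,6R)-6-(3-methoxy-3-oxopropyl)-2,6-dimethyl-4-(prop-1-en-2-yl)cyclohex-2-ene-1-carboxylic acid | C=C(C)[C@@H]1C=C(C)[C@H](C(=O)O)[C@](C)(CCC(=O)OC)C1 | intermediate
15 | mixed anhydride of 14 with isobutyl hydrogen carbonate | C=C(C)[C@@H]1C=C(C)[C@H](C(=O)OC(=O)OCC(C)C)[C@](C)(CCC(=O)OC)C1 | intermediate
16 | methyl 3-[(1R,2R,5S)-2-(hydroxymethyl)-1,3-dimethyl-5-(prop-1-en-2-yl)cyclohex-3-en-1-yl]propanoate | C=C(C)[C@@H]1C=C(C)[C@H](CO)[C@](C)(CCC(=O)OC)C1 | intermediate
17 | umbelliferone (7-hydroxy-2H-chromen-2-one) | O=c1ccc2ccc(O)cc2o1 | starting material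
18 | methyl 3-[(1R,2R,5S)-1,3-dimethyl-2-{[(2-oxo-2H-chromen-7-yl)oxy]methyl}-5-(prop-1-en-2-yl)cyclohex-3-en-1-yl]propanoate | C=C(C)[C@@H]1C=C(C)[C@H](COc2ccc3ccc(=O)oc3c2)[C@](C)(CCC(=O)OC)C1 | intermediate
19 | trilithium salt of the ring-opened (Z)-2-oxidocinnamate dicarboxylate derived from 18 | C=C(C)[C@@H]1C=C(C)[C@H](COc2ccc(/C=C\C(=O)[O-])c([O-])c2)[C@](C)(CCC(=O)[O-])C1.[Li+].[Li+].[Li+] | intermediate
20 | 3-[(1R,2R,5S)-1,3-dimethyl-2-{[(2-oxo-2H-chromen-7-yl)oxy]methyl}-5-(prop-1-en-2-yl)cyclohex-3-en-1-yl]propanoic acid (CNP0301632.1) | C=C(C)[C@@H]1C=C(C)[C@H](COc2ccc3ccc(=O)oc3c2)[C@](C)(CCC(=O)O)C1 | target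

**Step count**

Total steps: 13. Longest linear sequence: 12 steps (1 → 3 → 6 → 7 → 8 → 9 → 10 → 12 → 13 → 14 → 16 → 18 → 20); the diene (step 2) is a one-step side branch.

**Steps most likely to fail**

Step 3. The β-methyl group may retard the cycloaddition so much that oligomerisation, silyl transfer or hydrolysis of the diene outruns it. The fallback sets out from 3 and returns at 6, and activates the dienophile with a removable α-halogen. Bromine adds across the butenolide alkene of 3 to give the dibromolactone F1, and Et3N eliminates HBr to give the 3-bromo-4-methyl-5-menthyloxybutenolide F2. Its lower LUMO should let it take up diene 5 with the same regiochemical and facial sense, giving the C4-bromo adduct F3. Bu3SnH with azobisisobutyronitrile in benzene at 80 °C then replaces bromine by hydrogen through the C4 radical, which should accept hydrogen on the face that keeps the lactone cis-fused, so that 6 results.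

Step 7. Slow transmetalation at the hindered π-allyl complex may let β-hydride elimination toward C4 or C6 (diene formation), attack at C3, or erosion of stereochemical fidelity through palladium exchange compete with the coupling. The fallback sets out from 8 and returns at 10, and replaces inner-sphere delivery of a hard alkenyl group by outer-sphere attack of a stabilised carbon nucleophile (net retention through double inversion). Mitsunobu esterification of 8 with 4-nitrobenzoic acid (PPh3, DIAD) inverts C1 and gives the C1-epimeric 4-nitrobenzoate F4, with the ester on the lactone face. Pd(PPh3)4 ionises it from the methyl face, and the nitronate of nitroethane (DBU, THF) attacks C1 from the lactone face to give the 1-nitroethyl lactone acetal F5. A Nef reaction (DBU, then TiCl3 in NH4OAc buffer) gives the C1-acetyl lactone acetal F6. Methylenation with the non-basic Zn/CH2Br2/TiCl4 reagent, which tolerates epimerisable ketones and lactones, converts acetyl into isopropenyl and delivers 10.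

Step 5. Facial selectivity of hydride delivery may be poor if catalyst control and the conformational bias of the ring oppose each other, so that the C1 epimer forms in quantity. The fallback sets out from 7 and returns at 10. The C1-epimeric alcohol F7 (hydroxyl on the lactone face) is separated and not discarded. Mitsunobu esterification with 4-nitrobenzoic acid inverts C1 and gives the 4-nitrobenzoate F8, with the leaving group on the required methyl face. F8 is coupled with tributyl(isopropenyl)stannane under the conditions of step 7 in place of acetate 9, so that both C1 epimers converge on 10.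

**Further compounds**

F1 | step 3 | 3,4-dibromo-4-methyl-5-(l-menthyloxy)dihydrofuran-2(3H)-one (mixture at the two brominated carbons) | CC1(Br)C(Br)C(=O)O[C@H]1O[C@@H]2C[C@H](C)CC[C@H]2C(C)C
F2 | step 3 | (5R)-3-bromo-4-methyl-5-(l-menthyloxy)furan-2(5H)-one | CC1=C(Br)C(=O)O[C@H]1O[C@@H]2C[C@H](C)CC[C@H]2C(C)C
F3 | step 3 | C4-bromo analogue of adduct 6 (bromine at the ring-fusion carbon, cis-fused) | CC(C)(C)[Si](C)(C)OC1=C[C@H](C)[C@](Br)(C2=O)[C@](C)([C@H](O[C@@H]3C[C@H](C)CC[C@H]3C(C)C)O2)C1
F4 | step 7 | C1-epimeric 4-nitrobenzoate derived from 8 (ester on the lactone face) | O=C(O[C@@H]1C=C(C)[C@H](C2=O)[C@](C)([C@H](O[C@@H]3C[C@H](C)CC[C@H]3C(C)C)O2)C1)c1ccc(cc1)[N+](=O)[O-]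
F5 | step 7 | C1-(1-nitroethyl) lactone acetal (side-chain epimers; substituent on the lactone face) | CC([N+](=O)[O-])[C@@H]1C=C(C)[C@H](C2=O)[C@](C)([C@H](O[C@@H]3C[C@H](C)CC[C@H]3C(C)C)O2)C1
F6 | step 7 | C1-acetyl lactone acetal (acetyl on the lactone face) | CC(=O)[C@@H]1C=C(C)[C@H](C2=O)[C@](C)([C@H](O[C@@H]3C[C@H](C)CC[C@H]3C(C)C)O2)C1
F7 | step 5 | C1 epimer of alcohol 8 (hydroxyl on the lactone face) | O[C@@H]1C=C(C)[C@H](C2=O)[C@](C)([C@H](O[C@@H]3C[C@H](C)CC[C@H]3C(C)C)O2)C1
F8 | step 5 | 4-nitrobenzoate with the C1 configuration of 8 (ester on the methyl face) | O=C(O[C@H]1C=C(C)[C@H](C2=O)[C@](C)([C@H](O[C@@H]3C[C@H](C)CC[C@H]3C(C)C)O2)C1)c1ccc(cc1)[N+](=O)[O-]
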